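(The numbers of this flask were set for the occasion; the result is computed.)

The leftover I reckoned from was the free monomer that the protic impurity spares: 8.00 mM of 10 mM, since at the charged concentrations the impurity's half-life of 0.13 h is shorter than the 1.9 h of the pre-initiator.

free monomer 10 mM; protic impurity 2.00 mM; pre-initiator 2.5 mol%; time 10 h

    free monomer + initiator → living end + monomer in chains (k1 = 0.449 /M/min)
    free monomer + living end → monomer in chains + living end, rate k2*[living end]*[free monomer] (k2 = 95.7 /M/min)
    protic impurity + free monomer → quenched substrate (k3 = 8.85 /M/min)
    free monomer + initiator → spent initiator (k4 = 4.32 /M/min)
    pre-initiator → initiator (k5 = 0.00622 /min)

- the average divides the monomer in chains by the number of chains begun, living and dead together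
- run time (flask): 10 h

* average number of monomer units in a chain (chains begun, living or dead) at 10 h
* part of the free monomer that has reacted at 10 h

I turned the question round and asked what a flask needs if most of its initiator is to begin chains rather than end as spent initiator. The initiating and the wasting step both take initiator with free monomer, so their rates keep the ratio of their constants at any [free monomer]. That frozen ratio gives 9.41%: the initiation share, the chain-starting constant over the sum of both constants, a selectivity in the usual term. A share above half needs the chain-starting constant to exceed the wasting one, but in this flask the wasting 4.32 /M/min is ten times the chain-starting 0.449 /M/min. So the 0.250 mM of pre-initiator charged gives 0.0235 mM of chains once fully released. Spread over the spared monomer, that makes 340 units per chain, a plain division and not a bound. I did not reckon how far growth gets in 10 h, so this figure is no estimate of the average at that time.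

The forecast gave 210 units and 70% reacted, lower than my division, holding that “the slowly released initiator is mostly wasted”.

The flask gave 209 units per chain and 69.6% reacted, as the forecast said. At 10.0 h the flask still held 30.4% of its free monomer, and its average stood below the 330 read at 100 h. The initiation share, applied to the charge less the 2.4% of pre-initiator and the 0.00338 mM of initiator still in the flask at 10.0 h, gives 0.0226 mM of chains, against 0.0227 mM of living end in the flask at that time. For the neighbour flask with 1 mol% of pre-initiator the same reckoning gives 0.00912 mM, and that flask held 0.00912 mM of living end at 10.0 h.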